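## Retrosynthetic overview
1. The prenyl group comes from an allyl group by cross-metathesis in the last step.
2. The CH2 bridge comes from conjugate (Friedel–Crafts type) addition of the ring B aryl ketone to a methylene trione, which is released from a ring A Mannich base.
3. Key bond, C4–CH2(allyl): ring carbon C3 of an aromatic acylphloroglucinol is made electrophilic on a chiral trivalent-iodine centre (enolonium equivalent) and is attacked by allyltrimethylsilane. Two normally nucleophilic carbons are joined, ring A is dearomatised, and the only stereocentre is set.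
4. The CH2NMe2 group blocks the one free ring A position during the key step and later becomes the bridge carbon. The acyl groups come from Friedel–Crafts (ring A) and Houben–Hoesch (ring B) acylation.
5. Ring order: no ring is built. Both six-membered rings are bought as arenes (2-methylphloroglucinol and 5-methoxyresorcinol).

Assumption: dearomatised compounds are drawn in the enol tautomer of the target SMILES and CIP labels refer to that drawing; the enantiomer of the iodoarene (either is available from lactate) is chosen to give the R centre, which is to be checked by ECD or X-ray on 8.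

## Route

Step 1
Reactants: 1 2-methylphloroglucinol; 2 butanoyl chloride
Product: 3 1-(2,4,6-trihydroxy-3-methylphenyl)butan-1-one
Conditions: AlCl3 (4 equiv), CH2Cl2/PhNO2, 0 → 40 °C; aq. HCl
Reagents that add atoms: butanoyl chloride 2, CCCC(=O)Cl
Why: Friedel–Crafts C-acylation, in which the two free ring positions of 1 are equivalent and the chelated first acyl group deactivates the ring against a second acylation, so one regioisomer forms and no stereocentre is created.

Step 2
Reactants: 3 1-(2,4,6-trihydroxy-3-methylphenyl)butan-1-one; 4 bis(dimethylamino)methane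
Product: 5 1-{3-[(dimethylamino)methyl]-2,4,6-trihydroxy-5-methylphenyl}butan-1-one
Conditions: CH2(NMe2)2 (1.2 equiv), THF, 0 °C → rt
Reagents that add atoms: bis(dimethylamino)methane 4, CN(C)CN(C)C
Why: Phenol Mannich reaction, in which the acidic phenol protonates the aminal to release CH2=NMe2+, which can attack only the single free ring carbon; the new group blocks that position for step 3 and is the future bridge carbon.

Step 3 (key step)
Reactants: 5 1-{3-[(dimethylamino)methyl]-2,4,6-trihydroxy-5-methylphenyl}butan-1-one; 6 allyltrimethylsilane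
Product: 8 (4R)-2-butanoyl-6-[(dimethylamino)methyl]-3,5-dihydroxy-4-methyl-4-(prop-2-en-1-yl)cyclohexa-2,5-dien-1-one, via iodanyl phenolate 7 (not isolated)
Conditions: C2-symmetric 2-iodo-1,3-bis[1-(mesitylcarbamoyl)ethoxy]benzene (10 mol %, the enantiomer that gives the 4R dienone), mCPBA (1.2 equiv), CF3CO2H (1.5 equiv, premixed with 5), allylSiMe3 (5 equiv), CH2Cl2/(CF3)2CHOH 4:1, −20 °C; pH 7 buffer
Reagents that add atoms: allyltrimethylsilane 6, C=CC[Si](C)(C)C
Why: Proposed new method: mCPBA oxidises the iodoarene to its trivalent-iodine dicarboxylate, ligand exchange with the unchelated 4-OH gives 7 in which the normally nucleophilic ring carbon C3 is an enolonium-type electrophile, and the γ-carbon of the allylsilane (also a nucleophile) attacks C3 in SN2′ fashion anti to the departing iodoarene before Me3Si+ is lost, while C5 is switched off by the neighbouring ammonium group (the protonated amine is also safe from the peracid) and C1 by the acyl group; the hydrogen-bonded lactamide arms of the C2-symmetric iodane cover one face of the bound phenolate so the allyl group enters from the open face and sets the quaternary centre as R; the closest known reaction types are the racemic oxidative Hosomi–Sakurai allylation of phenols with PhI(OAc)2 in (CF3)2CHOH, the Kita-type enantioselective dearomatising spirolactonisation with this catalyst class and mCPBA, and chiral-iodoarene-catalysed enolonium C–C coupling of 1,3-dicarbonyl compounds with arenes.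

Step 4
Reactants: 9 5-methoxyresorcinol; 10 hexanenitrile
Product: 12 1-(2,4-dihydroxy-6-methoxyphenyl)hexan-1-one, via ketiminium chloride 11 (not isolated)
Conditions: HCl (g), ZnCl2 (0.3 equiv), Et2O, 0 °C; then H2O, reflux
Reagents that add atoms: hexanenitrile 10, CCCCCC#N; water, O
Why: Houben–Hoesch acylation, in which the activated nitrile attacks para to a free OH at one of the two equivalent sites between OH and OMe rather than the more crowded site between the two OH groups, hydrolysis of 11 gives the ketone, and the minor 2,6-dihydroxy-4-methoxy isomer is removed by chromatography.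

Step 5
Reactants: 8 (4R)-allyl Mannich dienone; 12 1-(2,4-dihydroxy-6-methoxyphenyl)hexan-1-one
Product: 14 (4R)-2-butanoyl-6-[(3-hexanoyl-2,6-dihydroxy-4-methoxyphenyl)methyl]-3,5-dihydroxy-4-methyl-4-(prop-2-en-1-yl)cyclohexa-2,5-dien-1-one, via methylene trione 13 (not isolated)
Conditions: 12 (1.3 equiv), 1,4-dioxane, 80 °C, N2 sparge; 1 M HCl wash
Reagents that add atoms: 1-(2,4-dihydroxy-6-methoxyphenyl)hexan-1-one 12, CCCCCC(=O)c1c(OC)cc(O)cc1O
Why: Retro-Mannich elimination followed by Friedel–Crafts-type conjugate addition (o-quinone-methide chemistry), in which zwitterionic 8 loses Me2NH to give 13, which is captured by the most nucleophilic carbon of 12 (C3, flanked by two OH groups); only ring A can become the electrophile, so cross-coupling is built in, and the all-carbon quaternary centre is untouched.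

Step 6
Reactants: 14 (4R)-allyl methylene-bridged dimer; 15 2-methyl-2-butene
Product: 16 (4R)-2-butanoyl-6-[(3-hexanoyl-2,6-dihydroxy-4-methoxyphenyl)methyl]-3,5-dihydroxy-4-methyl-4-(3-methylbut-2-en-1-yl)cyclohexa-2,5-dien-1-one (target)
Conditions: second-generation Hoveyda–Grubbs catalyst, (1,3-dimesitylimidazolidin-2-ylidene)dichloro(2-isopropoxybenzylidene)ruthenium (5 mol %), 2-methyl-2-butene/CH2Cl2 1:1, 40 °C, sealed tube
Reagents that add atoms: 2-methyl-2-butene 15, CC=C(C)C
Why: Olefin cross-metathesis, in which the unhindered terminal allyl alkene exchanges its CH2 terminus for the CMe2 terminus of excess 2-methyl-2-butene, propene escapes, the trisubstituted product is not re-engaged by the catalyst, and the neutral conditions avoid chroman formation and leave the stereocentre untouched.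

## Compound list
1 | 2-methylphloroglucinol (2-methylbenzene-1,3,5-triol) | Cc1c(O)cc(O)cc1O | starting material
2 | butanoyl chloride | CCCC(=O)Cl | starting material
3 | 1-(2,4,6-trihydroxy-3-methylphenyl)butan-1-one | CCCC(=O)c1c(O)cc(O)c(C)c1O | intermediate
4 | bis(dimethylamino)methane | CN(C)CN(C)C | starting material
5 | 1-{3-[(dimethylamino)methyl]-2,4,6-trihydroxy-5-methylphenyl}butan-1-one | CCCC(=O)c1c(O)c(CN(C)C)c(O)c(C)c1O | intermediate
6 | allyltrimethylsilane | C=CC[Si](C)(C)C | starting material
7 | 4-O-bound trivalent-iodine phenolate of 5 carrying the C2-symmetric bis(lactamide) aryl ligand and a 3-chlorobenzoate ligand (enolonium equivalent, not isolated, amine protonated in the flask; lactamide stereocentres left unspecified in the SMILES) | CCCC(=O)c1c(O)c(CN(C)C)c(OI(OC(=O)c2cccc(Cl)c2)c2c(OC(C)C(=O)Nc3c(C)cc(C)cc3C)cccc2OC(C)C(=O)Nc2c(C)cc(C)cc2C)c(C)c1O | intermediate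
8 | (4R)-2-butanoyl-6-[(dimethylamino)methyl]-3,5-dihydroxy-4-methyl-4-(prop-2-en-1-yl)cyclohexa-2,5-dien-1-one | CN(C)CC1=C(O)[C@@](C)(CC=C)C(O)=C(C(=O)CCC)C1=O | intermediate
9 | 5-methoxyresorcinol (5-methoxybenzene-1,3-diol) | COc1cc(O)cc(O)c1 | starting material
10 | hexanenitrile | CCCCCC#N | starting material
11 | 1-(2,4-dihydroxy-6-methoxyphenyl)hexan-1-iminium chloride (not isolated) | CCCCCC(=[NH2+])c1c(O)cc(O)cc1OC.[Cl-] | intermediate
12 | 1-(2,4-dihydroxy-6-methoxyphenyl)hexan-1-one | CCCCCC(=O)c1c(OC)cc(O)cc1O | intermediate
13 | 2-butanoyl-3-hydroxy-4-methyl-6-methylidene-4-(prop-2-en-1-yl)cyclohex-2-ene-1,5-dione (not isolated; same spatial arrangement as 8, CIP label 4S in this tautomer) | C=C1C(=O)[C@@](C)(CC=C)C(O)=C(C(=O)CCC)C1=O | intermediate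
14 | (4R)-2-butanoyl-6-[(3-hexanoyl-2,6-dihydroxy-4-methoxyphenyl)methyl]-3,5-dihydroxy-4-methyl-4-(prop-2-en-1-yl)cyclohexa-2,5-dien-1-one | CCCCCC(=O)c1c(OC)cc(O)c(CC2=C(O)[C@@](C)(CC=C)C(O)=C(C(=O)CCC)C2=O)c1O | intermediate
15 | 2-methyl-2-butene | CC=C(C)C | starting material
16 | (4R)-2-butanoyl-6-[(3-hexanoyl-2,6-dihydroxy-4-methoxyphenyl)methyl]-3,5-dihydroxy-4-methyl-4-(3-methylbut-2-en-1-yl)cyclohexa-2,5-dien-1-one (CNP0219201.1) | CCCCCC(=O)c1c(OC)cc(O)c(CC2=C(O)[C@@](C)(CC=C(C)C)C(O)=C(C(=O)CCC)C2=O)c1O | target

## Step count
- Total steps: 6.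
- Longest linear sequence: 5 (steps 1, 2, 3, 5, 6).

## Steps most likely to fail

**Step 3.** This is a new reaction. The risks are low facial selectivity, loss of a methyl proton to give a quinone methide, and capture of the β-silyl cation by a ring oxygen. The fallback sets out from 5 and gives up catalyst control of the stereocentre. The same polarity-reversed allylation is run with achiral PhI(OAc)2, allyltrimethylsilane 6 and CF3CO2H in (CF3)2CHOH/CH2Cl2 at −20 °C. This gives the racemic allyl Mannich dienone F1. F1 is then resolved classically through its basic nitrogen: with the appropriate enantiomer of the resolving acid, the camphor-10-sulfonate salt of the R enantiomer F2 is fractionally crystallised from EtOAc/EtOH. Neutralisation at pH 7 liberates the free compound, and the fallback rejoins the route at 8.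

**Step 5.** The risks are attack through C5 instead of C3 of 12 and heat- or amine-induced exchange of the methylene bridge. The fallback sets out from 8 and replaces thermal amine extrusion by an isolable sulfone relay that works at room temperature. Sodium 4-methylbenzenesulfinate in aqueous AcOH/EtOH at 50 °C converts 8 into the crystalline allyl dienone tolylsulfonylmethyl derivative F3. It has the same spatial arrangement, but the CIP label is 4S because of sulfur priority. F3 is purified and then stirred with 12 and NaHCO3 in MeCN at rt. Sulfinate is lost to give 13 slowly at low concentration with no amine present, and the phenolate of 12 adds to it. The fallback rejoins the route at 14.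

**Step 6.** The risks are chelation of ruthenium by the enolised β-triketone and incomplete exchange. The fallback sets out from 8 and builds the prenyl group without metathesis, before ring B is attached.
- The trifluoroacetate salt of 8 is cleaved with OsO4 (2 mol %) and NaIO4 in THF/H2O. This gives the (4R)-oxoethyl Mannich dienone F4, which is partly present as its cyclic hemiacetal.
- Wittig olefination with Ph3P=CMe2 follows (isopropyltriphenylphosphonium iodide and KN(SiMe3)2, 4 equiv to cover the acidic sites, THF, −78 °C → rt). This gives the (4R)-prenyl Mannich dienone F5.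
- Heating F5 with 12 in 1,4-dioxane at 80 °C, as in step 5, releases the prenyl methylene trione F6, which is trapped by 12. The fallback rejoins the route at 16.

## Further compounds
F1 | step 3 | racemic 2-butanoyl-6-[(dimethylamino)methyl]-3,5-dihydroxy-4-methyl-4-(prop-2-en-1-yl)cyclohexa-2,5-dien-1-one | CN(C)CC1=C(O)C(C)(CC=C)C(O)=C(C(=O)CCC)C1=O
F2 | step 3 | camphor-10-sulfonate salt of (4R)-8 (one enantiomer of the anion, its stereocentres left unspecified in the SMILES) | C[NH+](C)CC1=C(O)[C@@](C)(CC=C)C(O)=C(C(=O)CCC)C1=O.CC1(C)C2CCC1(C(=O)C2)CS(=O)(=O)[O-]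
F3 | step 5 | 2-butanoyl-3,5-dihydroxy-4-methyl-6-{[(4-methylphenyl)sulfonyl]methyl}-4-(prop-2-en-1-yl)cyclohexa-2,5-dien-1-one, same spatial arrangement as 8 (CIP 4S) | Cc1ccc(cc1)S(=O)(=O)CC1=C(O)[C@@](C)(CC=C)C(O)=C(C(=O)CCC)C1=O
F4 | step 6 | (4R)-2-butanoyl-6-[(dimethylamino)methyl]-3,5-dihydroxy-4-methyl-4-(2-oxoethyl)cyclohexa-2,5-dien-1-one | CN(C)CC1=C(O)[C@@](C)(CC=O)C(O)=C(C(=O)CCC)C1=O
F5 | step 6 | (4R)-2-butanoyl-6-[(dimethylamino)methyl]-3,5-dihydroxy-4-methyl-4-(3-methylbut-2-en-1-yl)cyclohexa-2,5-dien-1-one | CN(C)CC1=C(O)[C@@](C)(CC=C(C)C)C(O)=C(C(=O)CCC)C1=O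
F6 | step 6 | 2-butanoyl-3-hydroxy-4-methyl-6-methylidene-4-(3-methylbut-2-en-1-yl)cyclohex-2-ene-1,5-dione, same spatial arrangement as F5 (CIP 4S in this tautomer) | C=C1C(=O)[C@@](C)(CC=C(C)C)C(O)=C(C(=O)CCC)C1=O
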